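**Retrosynthetic overview**

- Feature: in ring A the ester carbon C1 lies between the phenolic carbon C6 (C6–OH) and the diaryl-ether carbon C2 (C2–O–ring B). A C1–C2 aryne that carries the C6 oxygen can therefore take up the ring B phenoxide at C2 and CO2 at C1 with predictable orientation.
- Endgame: target ⇐ bis-MOM methyl ester ⇐ bis-MOM benzoic acid ⇐ ring A o-silylaryl triflate + caesium phenoxide of ring B + CO2.
- Ring A precursor: 2-bromo-3-methylphenol → MOM ether → sterically controlled C–H borylation/oxidation (the future triflate oxygen) → prenyl at the C–Br carbon → carbamate-directed silylation between the two oxygens → triflate.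
- Ring B phenol: 3,5-dimethoxybenzyl alcohol → ortho-bromination → MOM ether → Br/Li exchange, borylation, oxidation.
- No ring is formed in the route; both benzene rings come from the starting materials and are joined in the key step.

Key step: step 10

Remark: the target has no stereocentre and its alkene carries two identical methyl groups, so no stereocontrol is needed; ring A is built from 2-bromo-3-methylphenol so that its two oxygens are never equivalent and need no selective protection.

**Step 1**
Reactants: 1 2-bromo-3-methylphenol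
Product: 2 2-bromo-1-(methoxymethoxy)-3-methylbenzene
Conditions: NaH, MOMCl, THF, 0 °C → rt
Reagents that add atoms: chloromethyl methyl ether, COCCl
Why: Williamson-type O-alkylation of the sodium phenoxide installs the MOM acetal, which later directs lithiation, polarises the aryne and is removed by mild acid.

**Step 2**
Reactants: 2 2-bromo-1-(methoxymethoxy)-3-methylbenzene
Product: 4 4-bromo-3-(methoxymethoxy)-5-methylphenol, via aryl pinacol boronate 3 (not isolated)
Conditions: [Ir(OMe)(cod)]2 (cat.), 4,4'-di-tert-butyl-2,2'-bipyridine (cat.), B2pin2, THF, 80 °C; then aq. NaOH, 30% H2O2, 0 °C → rt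
Reagents that add atoms: bis(pinacolato)diboron, CC1(C)OB(OC1(C)C)B1OC(C)(C)C(C)(C)O1 (boron of 3 only); hydrogen peroxide, OO
Why: Iridium-catalysed aromatic C–H borylation is sterically controlled and should occur only at the one CH with no ortho substituent (meta to OMOM and to methyl, para to bromine), and alkaline peroxide oxidation of the C–B bond then gives the phenol, so the two ring A oxygens are differentiated by construction.

**Step 3**
Reactants: 4 4-bromo-3-(methoxymethoxy)-5-methylphenol; 5 1-bromo-3-methylbut-2-ene (prenyl bromide)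
Product: 8 3-(methoxymethoxy)-5-methyl-4-(3-methylbut-2-en-1-yl)phenol, via dilithiated phenoxide 6 (not isolated), via arylcopper phenoxide 7 (not isolated)
Conditions: n-BuLi (1 equiv), THF, −78 °C; t-BuLi (2 equiv), −78 °C; CuBr·SMe2 (1 equiv), −78 → −40 °C; 5, −78 → 0 °C; aq. NH4Cl
Reagents that add atoms: n-butyllithium, [Li]CCCC, and tert-butyllithium, [Li]C(C)(C)C (lithium of 6 and 7 only); copper bromide–dimethyl sulfide, Br[Cu].CSC (copper of 7 only)
Why: Deprotonation of the phenol, bromine–lithium exchange, transmetalation to monovalent copper and SN2 allylation with prenyl bromide should place the prenyl group exactly at the former C–Br carbon, the lithium phenoxide being too poor a nucleophile at low temperature to compete for the allylic bromide.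

**Step 4**
Reactants: 8 3-(methoxymethoxy)-5-methyl-4-(3-methylbut-2-en-1-yl)phenol
Product: 9 3-(methoxymethoxy)-5-methyl-4-(3-methylbut-2-en-1-yl)phenyl N-(propan-2-yl)carbamate
Conditions: i-PrNCO, Et3N (cat.), CH2Cl2, rt
Reagents that add atoms: isopropyl isocyanate, CC(C)N=C=O
Why: Base-catalysed addition of the phenol to the isocyanate (carbamoylation) gives an N-monoalkyl carbamate that is a strong ortho-director and can later be removed under mild amine conditions.

**Step 5**
Reactants: 9 3-(methoxymethoxy)-5-methyl-4-(3-methylbut-2-en-1-yl)phenyl N-(propan-2-yl)carbamate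
Product: 12 3-(methoxymethoxy)-5-methyl-4-(3-methylbut-2-en-1-yl)-2-(trimethylsilyl)phenyl N-(propan-2-yl)carbamate, via N-silyl carbamate 10 (not isolated), via ortho-lithiated N-silyl carbamate 11 (not isolated)
Conditions: TBSOTf, TMEDA, Et2O, 0 °C → rt; TMEDA, n-BuLi, −78 °C; TMSCl, −78 °C → rt; aq. citric acid
Reagents that add atoms: tert-butyldimethylsilyl triflate, CC(C)(C)[Si](C)(C)OS(=O)(=O)C(F)(F)F (silyl group of 10 and 11 only); n-butyllithium, [Li]CCCC (lithium of 11 only); chlorotrimethylsilane, C[Si](C)(C)Cl
Why: Directed ortho-metalation: after in situ N-silylation the carbamate and the OMOM group together direct n-BuLi to the single CH between the two oxygens, which should be kinetically far more acidic than the CH next to methyl or the benzylic/allylic CH2, and TMSCl traps the aryllithium before the N-silyl group is lost on aqueous work-up.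

**Step 6**
Reactants: 12 3-(methoxymethoxy)-5-methyl-4-(3-methylbut-2-en-1-yl)-2-(trimethylsilyl)phenyl N-(propan-2-yl)carbamate
Product: 14 3-(methoxymethoxy)-5-methyl-4-(3-methylbut-2-en-1-yl)-2-(trimethylsilyl)phenyl trifluoromethanesulfonate, via DBU-H silylphenoxide 13 (not isolated)
Conditions: DBU, Et2NH, MeCN, 40 °C; then PhNTf2, rt
Reagents that add atoms: 1,8-diazabicyclo[5.4.0]undec-7-ene, C1CCC2=NCCCN2CC1 (cation of 13 only); N-phenylbis(trifluoromethanesulfonimide), O=S(=O)(N(c1ccccc1)S(=O)(=O)C(F)(F)F)C(F)(F)F
Why: DBU promotes E1cB loss of isopropyl isocyanate (scavenged by Et2NH) from the N–H carbamate and the liberated 2-silylphenoxide is O-triflated in the same flask, so the protodesilylation-prone free silylphenol is never isolated.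

**Step 7**
Reactants: 15 (3,5-dimethoxyphenyl)methanol
Product: 16 (2-bromo-3,5-dimethoxyphenyl)methanol
Conditions: NBS, CH2Cl2, 0 °C → rt
Reagents that add atoms: N-bromosuccinimide, O=C1CCC(=O)N1Br
Why: Electrophilic aromatic bromination should occur next to the CH2OH group, para to one methoxy group and ortho to the other, because the position between the two methoxy groups is the more hindered one.

**Step 8**
Reactants: 16 (2-bromo-3,5-dimethoxyphenyl)methanol
Product: 17 2-bromo-1,5-dimethoxy-3-[(methoxymethoxy)methyl]benzene
Conditions: NaH, MOMCl, THF, 0 °C → rt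
Reagents that add atoms: chloromethyl methyl ether, COCCl
Why: Williamson-type alkylation of the sodium alkoxide masks the benzylic alcohol with a group that carries no acidic proton and tolerates organolithium, fluoride and carbonate base.

**Step 9**
Reactants: 17 2-bromo-1,5-dimethoxy-3-[(methoxymethoxy)methyl]benzene
Product: 20 2,4-dimethoxy-6-[(methoxymethoxy)methyl]phenol, via aryllithium 18 (not isolated), via dimethyl arylboronate 19 (not isolated)
Conditions: n-BuLi, THF, −78 °C; B(OMe)3, −78 °C → rt; then aq. NaOH, 30% H2O2, 0 °C → rt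
Reagents that add atoms: n-butyllithium, [Li]CCCC (lithium of 18 only); trimethyl borate, COB(OC)OC (boron and methoxy groups of 19 only); hydrogen peroxide, OO
Why: Bromine–lithium exchange, borylation and oxidative C–B to C–O conversion with alkaline peroxide replace the bromine by hydroxyl at the same carbon, which fixes the phenol position without any selectivity issue.

**Step 10**
Reactants: 14 3-(methoxymethoxy)-5-methyl-4-(3-methylbut-2-en-1-yl)-2-(trimethylsilyl)phenyl trifluoromethanesulfonate; 20 2,4-dimethoxy-6-[(methoxymethoxy)methyl]phenol; 21 carbon dioxide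
Product: 24 6-{2,4-dimethoxy-6-[(methoxymethoxy)methyl]phenoxy}-2-(methoxymethoxy)-4-methyl-3-(3-methylbut-2-en-1-yl)benzoic acid, via caesium aryloxide 22 (not isolated), via aryne 23 (not isolated)
Conditions: 20 (1.5 equiv), CsOH·H2O, MeOH, rt; evaporate, toluene azeotrope, dry in vacuo; then 14, CsF, 18-crown-6, THF, CO2 (1 atm), 0 °C → rt; cold 0.5 M HCl to pH 3–4
Reagents that add atoms: caesium hydroxide, [Cs+].[OH-] (caesium of 22 only)
Why: Proposed new method: fluoride attacks the silicon of 14 and triflate leaves, giving aryne 23 (fluoride-induced 1,2-elimination of an o-silylaryl triflate), to which the anhydrous caesium phenoxide 22 adds through oxygen at C2, the aryne carbon remote from the OMOM group, so that the carbanion develops at C1 beside the inductively withdrawing C6–O bond. With no proton donor in the medium this aryl anion should be captured by CO2, so the O–C2 ether bond and the C1–carboxyl bond form in one operation. The closest known reaction types are the three-component coupling of arynes with amines and CO2 to give anthranilic acids and the fluoride-mediated O-arylation of phenols by arynes; a phenoxide as the nucleophilic partner of the carboxylative coupling is the untested element. No ring is closed and no stereocentre is formed. The step needs regioselective addition across the aryne, secured by the polarisation of a 3-alkoxyaryne and by C2 being flanked only by hydrogen, and carboxylation in preference to protonation, secured by complete deprotonation of 20, an aprotic solvent and a CO2 atmosphere (reversible carbonate formation at the phenoxide oxygen should be tolerated as carbamate formation is in the amine case).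

**Step 11**
Reactants: 24 6-{2,4-dimethoxy-6-[(methoxymethoxy)methyl]phenoxy}-2-(methoxymethoxy)-4-methyl-3-(3-methylbut-2-en-1-yl)benzoic acid
Product: 25 methyl 6-{2,4-dimethoxy-6-[(methoxymethoxy)methyl]phenoxy}-2-(methoxymethoxy)-4-methyl-3-(3-methylbut-2-en-1-yl)benzoate
Conditions: MeI, K2CO3, DMF, rt
Reagents that add atoms: iodomethane, CI
Why: SN2 O-alkylation of the potassium carboxylate is insensitive to the two ortho substituents that would block Fischer esterification, and no free phenol is present to be methylated.

**Step 12**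
Reactants: 25 methyl 6-{2,4-dimethoxy-6-[(methoxymethoxy)methyl]phenoxy}-2-(methoxymethoxy)-4-methyl-3-(3-methylbut-2-en-1-yl)benzoate
Product: 26 methyl 6-[2-(hydroxymethyl)-4,6-dimethoxyphenoxy]-2-hydroxy-4-methyl-3-(3-methylbut-2-en-1-yl)benzoate
Conditions: HCl (ca. 1 M) in MeOH, rt → 40 °C
Reagents that add atoms: none
Why: Acid-catalysed acetal exchange with methanol (MOM ether methanolysis) should remove both MOM groups as dimethoxymethane, while the methyl ester is degenerate towards methanolysis and the freed C6–OH is held in a hydrogen bond to the ester, which disfavours acid-promoted chroman closure onto the prenyl group.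

**Compound list**

1 | 2-bromo-3-methylphenol | Cc1cccc(O)c1Br | starting material
2 | 2-bromo-1-(methoxymethoxy)-3-methylbenzene | COCOc1cccc(C)c1Br | intermediate
3 | 2-[4-bromo-3-(methoxymethoxy)-5-methylphenyl]-4,4,5,5-tetramethyl-1,3,2-dioxaborolane (not isolated) | COCOc1cc(B2OC(C)(C)C(C)(C)O2)cc(C)c1Br | intermediate
4 | 4-bromo-3-(methoxymethoxy)-5-methylphenol | COCOc1cc(O)cc(C)c1Br | intermediate
5 | 1-bromo-3-methylbut-2-ene (prenyl bromide) | CC(C)=CCBr | starting material
6 | lithium 4-lithio-3-(methoxymethoxy)-5-methylphenoxide (not isolated) | COCOc1cc([O-])cc(C)c1[Li].[Li+] | intermediate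
7 | lithium 4-cuprio-3-(methoxymethoxy)-5-methylphenoxide, arylcopper of monovalent copper (not isolated) | COCOc1cc([O-])cc(C)c1[Cu].[Li+] | intermediate
8 | 3-(methoxymethoxy)-5-methyl-4-(3-methylbut-2-en-1-yl)phenol | COCOc1cc(O)cc(C)c1CC=C(C)C | intermediate
9 | 3-(methoxymethoxy)-5-methyl-4-(3-methylbut-2-en-1-yl)phenyl N-(propan-2-yl)carbamate | COCOc1cc(OC(=O)NC(C)C)cc(C)c1CC=C(C)C | intermediate
10 | 3-(methoxymethoxy)-5-methyl-4-(3-methylbut-2-en-1-yl)phenyl N-(tert-butyldimethylsilyl)-N-(propan-2-yl)carbamate (not isolated) | COCOc1cc(OC(=O)N(C(C)C)[Si](C)(C)C(C)(C)C)cc(C)c1CC=C(C)C | intermediate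
11 | 2-lithio-3-(methoxymethoxy)-5-methyl-4-(3-methylbut-2-en-1-yl)phenyl N-(tert-butyldimethylsilyl)-N-(propan-2-yl)carbamate (not isolated) | COCOc1c(CC=C(C)C)c(C)cc(OC(=O)N(C(C)C)[Si](C)(C)C(C)(C)C)c1[Li] | intermediate
12 | 3-(methoxymethoxy)-5-methyl-4-(3-methylbut-2-en-1-yl)-2-(trimethylsilyl)phenyl N-(propan-2-yl)carbamate | COCOc1c(CC=C(C)C)c(C)cc(OC(=O)NC(C)C)c1[Si](C)(C)C | intermediate
13 | DBU-H 3-(methoxymethoxy)-5-methyl-4-(3-methylbut-2-en-1-yl)-2-(trimethylsilyl)phenoxide (not isolated) | COCOc1c(CC=C(C)C)c(C)cc([O-])c1[Si](C)(C)C.C1CCC2=[NH+]CCCN2CC1 | intermediate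
14 | 3-(methoxymethoxy)-5-methyl-4-(3-methylbut-2-en-1-yl)-2-(trimethylsilyl)phenyl trifluoromethanesulfonate | COCOc1c(CC=C(C)C)c(C)cc(OS(=O)(=O)C(F)(F)F)c1[Si](C)(C)C | intermediate
15 | (3,5-dimethoxyphenyl)methanol | COc1cc(CO)cc(OC)c1 | starting material
16 | (2-bromo-3,5-dimethoxyphenyl)methanol | COc1cc(CO)c(Br)c(OC)c1 | intermediate
17 | 2-bromo-1,5-dimethoxy-3-[(methoxymethoxy)methyl]benzene | COCOCc1cc(OC)cc(OC)c1Br | intermediate
18 | {2,4-dimethoxy-6-[(methoxymethoxy)methyl]phenyl}lithium (not isolated) | COCOCc1cc(OC)cc(OC)c1[Li] | intermediate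
19 | dimethyl {2,4-dimethoxy-6-[(methoxymethoxy)methyl]phenyl}boronate (not isolated) | COCOCc1cc(OC)cc(OC)c1B(OC)OC | intermediate
20 | 2,4-dimethoxy-6-[(methoxymethoxy)methyl]phenol | COCOCc1cc(OC)cc(OC)c1O | intermediate
21 | carbon dioxide | O=C=O | starting material
22 | caesium 2,4-dimethoxy-6-[(methoxymethoxy)methyl]phenoxide (not isolated) | COCOCc1cc(OC)cc(OC)c1[O-].[Cs+] | intermediate
23 | 1,2-didehydro-3-(methoxymethoxy)-5-methyl-4-(3-methylbut-2-en-1-yl)benzene, the ring A aryne (not isolated) | COCOC1=C(CC=C(C)C)C(C)=CC#C1 | intermediate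
24 | 6-{2,4-dimethoxy-6-[(methoxymethoxy)methyl]phenoxy}-2-(methoxymethoxy)-4-methyl-3-(3-methylbut-2-en-1-yl)benzoic acid | OC(=O)c1c(Oc2c(COCOC)cc(OC)cc2OC)cc(C)c(CC=C(C)C)c1OCOC | intermediate
25 | methyl 6-{2,4-dimethoxy-6-[(methoxymethoxy)methyl]phenoxy}-2-(methoxymethoxy)-4-methyl-3-(3-methylbut-2-en-1-yl)benzoate | COC(=O)c1c(Oc2c(COCOC)cc(OC)cc2OC)cc(C)c(CC=C(C)C)c1OCOC | intermediate
26 | methyl 6-[2-(hydroxymethyl)-4,6-dimethoxyphenoxy]-2-hydroxy-4-methyl-3-(3-methylbut-2-en-1-yl)benzoate | COC(=O)c1c(Oc2c(CO)cc(OC)cc2OC)cc(C)c(CC=C(C)C)c1O | target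

**Step count and risks**

Total step count: 12 (ring A precursor steps 1–6, ring B phenol steps 7–9, then steps 10–12).
Longest linear sequence: 9 steps (steps 1–6, then 10–12).

Steps most likely to fail:

1. Step 10. The C1 aryl anion may be protonated before it meets CO2. The phenoxide may be held as its carbonate and add too slowly, so that fluoride, the product carboxylate or an ene reaction with a prenyl group consumes the aryne. Fallback by known reactions, forming the two bonds one after the other: it sets out from carbamate 9. The N-silylation/ortho-lithiation of step 5 (through 10 and 11) is quenched with methyl chloroformate in place of TMSCl to give methyl 2-(methoxymethoxy)-4-methyl-3-(3-methylbut-2-en-1-yl)-6-[(propan-2-ylcarbamoyl)oxy]benzoate F1. DBU/Et2NH in MeCN releases methyl 6-hydroxy-2-(methoxymethoxy)-4-methyl-3-(3-methylbut-2-en-1-yl)benzoate F2 as its DBU salt, which PhNTf2 converts in the same flask into methyl 2-(methoxymethoxy)-4-methyl-3-(3-methylbut-2-en-1-yl)-6-{[(trifluoromethyl)sulfonyl]oxy}benzoate F3. Palladium-catalysed C–O cross-coupling of F3 with phenol 20 (Pd2(dba)3 as source of zerovalent palladium, a bulky biaryl di-tert-butylphosphine, K3PO4, toluene, 100 °C) should then give ester 25, where the route is rejoined before step 12.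

2. Step 3. Bromine–lithium exchange on the electron-rich phenoxide may be incomplete, the aryl anion may be protonated, or the phenoxide oxygen or the tertiary allylic terminus may be alkylated instead. Fallback by cross-coupling on a neutral substrate: it sets out from phenol 4, which is carbamoylated first (i-PrNCO, Et3N cat.) to 4-bromo-3-(methoxymethoxy)-5-methylphenyl N-(propan-2-yl)carbamate F4. A linear-selective Negishi coupling (Pd(OAc)2, CPhos, THF, rt) with (3-methylbut-2-en-1-yl)zinc bromide F5, made from 5 with zinc dust and LiCl and used in excess to allow for the carbamate N–H, should give carbamate 9, where the route is rejoined before step 5.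

3. Step 12. Under protic acid the prenyl alkene may be protonated and captured by the neighbouring phenol (chroman closure) or by methanol before the less labile benzylic MOM ether is cleaved. Fallback by staged cleavage without free protic acid in the second stage: it sets out from ester 25. NaHSO4 on silica in CH2Cl2 at rt should remove only the phenolic MOM group to give methyl 6-{2,4-dimethoxy-6-[(methoxymethoxy)methyl]phenoxy}-2-hydroxy-4-methyl-3-(3-methylbut-2-en-1-yl)benzoate F6. TMSOTf/2,2'-bipyridyl in CH2Cl2 at 0 °C followed by water should then cleave the benzylic MOM ether, arriving at target 26.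

**Further compounds**

F1 | step 10 | methyl 2-(methoxymethoxy)-4-methyl-3-(3-methylbut-2-en-1-yl)-6-[(propan-2-ylcarbamoyl)oxy]benzoate | COC(=O)c1c(OC(=O)NC(C)C)cc(C)c(CC=C(C)C)c1OCOC
F2 | step 10 | methyl 6-hydroxy-2-(methoxymethoxy)-4-methyl-3-(3-methylbut-2-en-1-yl)benzoate | COC(=O)c1c(O)cc(C)c(CC=C(C)C)c1OCOC
F3 | step 10 | methyl 2-(methoxymethoxy)-4-methyl-3-(3-methylbut-2-en-1-yl)-6-{[(trifluoromethyl)sulfonyl]oxy}benzoate | COC(=O)c1c(OS(=O)(=O)C(F)(F)F)cc(C)c(CC=C(C)C)c1OCOC
F4 | step 3 | 4-bromo-3-(methoxymethoxy)-5-methylphenyl N-(propan-2-yl)carbamate | COCOc1cc(OC(=O)NC(C)C)cc(C)c1Br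
F5 | step 3 | (3-methylbut-2-en-1-yl)zinc bromide | CC(C)=CC[Zn]Br
F6 | step 12 | methyl 6-{2,4-dimethoxy-6-[(methoxymethoxy)methyl]phenoxy}-2-hydroxy-4-methyl-3-(3-methylbut-2-en-1-yl)benzoate | COC(=O)c1c(Oc2c(COCOC)cc(OC)cc2OC)cc(C)c(CC=C(C)C)c1O
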